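## Retrosynthetic overview

1. The dialdehyde comes from the 1,4-diol 18 by Swern oxidation; the (Z)-cinnamate comes from a phenylpropiolate by Lindlar semihydrogenation; the C4 methylene is carried as a β-hydroxysilane (Peterson) until the penultimate step.
2. Ring A is a reduced p-quinone: the C1 oxygen and the C4 methylene carbon are para, and the angular C10 methyl and the C3 methyl are the two methyls of 2,5-dimethyl-1,4-benzoquinone.
3. Ring B is disconnected by [4+2] across C5–C6 and C9–C10. The enabling feature is the C7=C8 double bond of ring B, flanked by C6 and C9 and opposite the C5–C10 ring-fusion bond shared with the 1,4-dioxygenated ring A. The diene is a vinylallene (C6=C7–C8=C9=CH2), so C9 leaves the cycloaddition as an exocyclic methylene.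
4. Stereorelay: C10 by catalyst in the cycloaddition; C5 by epimerisation to the trans-decalin; C3 by equilibration; C1 by axial hydride delivery; C9 by hydroboration anti to the angular methyl.
5. Ring order: ring A arrives intact from the quinone; ring B is the only ring formed, in the key step.

Key step: step 3

Remark on numbering: decalin positions are C1 (oxygen-bearing carbon), C2, C3 (secondary methyl), C4 (methylene carbon), C5 (ring-fusion CH), C6–C9 (ring B), C10 (angular-methyl carbon); β is the face of the angular methyl.

Assumption: the (S)-configured oxazaborolidinium ion is taken to leave open the quinone face that gives the (10S) adduct 6; if the other face reacts, the (R)-catalyst is used with no other change.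

Assumption: compounds 10–17 are drawn as the C4 epimer expected from equatorial attack; this centre is destroyed in step 12, so either epimer serves.

## Route

Step 1
Reactants: 1 4-chlorobut-2-yn-1-ol
Product: 2 tert-butyl[(4-chlorobut-2-yn-1-yl)oxy]dimethylsilane
Conditions: TBSCl, imidazole, CH2Cl2, 0 °C to rt
Reagents that add atoms: tert-butyldimethylsilyl chloride, CC(C)(C)[Si](C)(C)Cl
Why: Imidazole-promoted silylation of a primary alcohol is routine and leaves the propargylic chloride untouched; no stereocentre is formed.

Step 2
Reactants: 2 tert-butyl[(4-chlorobut-2-yn-1-yl)oxy]dimethylsilane; 3 vinylmagnesium bromide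
Product: 4 tert-butyldimethyl[(2-vinylbuta-2,3-dien-1-yl)oxy]silane (the vinylallene CH2=C=C(CH2OTBS)–CH=CH2)
Conditions: CuBr·SMe2 (5 mol %), THF, −60 to −20 °C
Reagents that add atoms: 3 vinylmagnesium bromide, C=C[Mg]Br
Why: Copper-catalysed SN2' substitution of a propargylic chloride by a Grignard reagent should deliver the vinyl group to the alkyne carbon remote from chloride and give the 1,1-disubstituted allene; no stereocentre is formed.

Step 3
Reactants: 4 tert-butyldimethyl[(2-vinylbuta-2,3-dien-1-yl)oxy]silane; 5 2,5-dimethyl-1,4-benzoquinone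
Product: 6 cis-fused enedione (10β-methyl, 5β-H; 10S): 8-(TBSO-methyl)-3,10-dimethyl-9-methylidene-decal-2,7-diene-1,4-dione
Conditions: (S)-B-(o-tolyl) oxazaborolidine from (S)-α,α-diphenylprolinol, activated with Tf2NH (20 mol %), CH2Cl2, −78 to −40 °C
Reagents that add atoms: none
Why: Proposed new method: a concerted but asynchronous [4+2] cycloaddition is proposed in which vinylallene 4 reacts through C6=C7–C8=C9 (vinyl group plus the inner allene π bond) with the C5=C10 bond of quinone 5 bound through its C1 carbonyl to the cationic boron Lewis acid; the closest known reactions are enantioselective Diels–Alder additions of simple dienes to 2,5-dialkylbenzoquinones under this catalyst type and thermal additions of vinylallenes to quinones, which have not been combined. Ring B is closed as a six-membered carbocycle by suprafacial [4+2] closure onto both quinone carbons, which is why the ring fusion is cis. The quaternary centre C10 is set by the catalyst, which leaves one face of the bound quinone open, and C5 follows from the suprafacial addition; C9 stays sp2 as the exocyclic methylene, so no endo/exo question arises and C9 is set in step 8. The step needs regioselectivity (C9 to the methyl-bearing C10, C6 to C5): the vinyl CH2 terminus C6 is the nucleophilic and least hindered end and should bond first to the unsubstituted β-carbon C5 of the activated C1 enone, and the small sp carbon C9 then closes onto the methyl-bearing α-carbon. It also needs mono-addition, which is secured because the two double bonds of 5 are equivalent, the C2=C3 bond left in 6 is a poorer dienophile than 5, and the transoid diene of 6 cannot act as a diene.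

Step 4
Reactants: 6 cis-fused enedione
Product: 7 trans-fused enedione (10β-methyl, 5α-H)
Conditions: DBU (0.1 equiv), CH2Cl2, 0 °C to rt
Reagents that add atoms: none
Why: Base-mediated epimerisation of a quinone Diels–Alder adduct through the C4 enolate inverts C5 (α to the C4 carbonyl); the trans-fused enedione with an axial angular methyl is expected to be the more stable isomer, as in classical quinone-adduct chemistry, and the quaternary C10 prevents aromatisation.

Step 5
Reactants: 7 trans-fused enedione
Product: 8 trans-fused diketone: 8-(TBSO-methyl)-3β,10β-dimethyl-9-methylidene-decal-7-ene-1,4-dione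
Conditions: Zn dust, AcOH, THF, 0 °C to rt
Reagents that add atoms: none
Why: Zn/AcOH reduction of an ene-1,4-dione saturates C2=C3; C3 is set by axial ketonisation and acid equilibration α to the C4 carbonyl, which places the methyl equatorial (3β).

Step 6
Reactants: 8 trans-fused diketone; 9 (trimethylsilyl)methylmagnesium chloride
Product: 10 4β-hydroxy-4α-[(trimethylsilyl)methyl] C1-ketone
Conditions: 9, anhydrous CeCl3, THF, −78 to −40 °C; aq. NH4Cl
Reagents that add atoms: 9 (trimethylsilyl)methylmagnesium chloride, C[Si](C)(C)C[Mg]Cl
Why: Non-basic organocerium 1,2-addition (first half of a Peterson olefination) should take the C4 carbonyl, flanked by two CH groups, in preference to the neopentyl C1 carbonyl; the new C4 centre (equatorial attack, away from the syn-axial angular methyl) is of no consequence, and the β-hydroxysilane masks the future methylene against hydroboration.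

Step 7
Reactants: 10 4β-hydroxy-4α-[(trimethylsilyl)methyl] C1-ketone
Product: 11 1β,4β-diol
Conditions: NaBH4, MeOH/THF, 0 °C
Reagents that add atoms: none
Why: Borohydride reduction by axial attack on the α-face, opposite the adjacent axial angular methyl, should give the equatorial 1β alcohol and so set C1.

Step 8
Reactants: 11 1β,4β-diol
Product: 13 triol bearing the 9β-hydroxymethyl group (9α-H), via alkylborane 12 (not isolated)
Conditions: 9-BBN (3 equiv), THF, 0 to 40 °C; then 30% H2O2, aq. NaOAc, 0 °C to rt
Reagents that add atoms: 9-borabicyclo[3.3.1]nonane, [H]B1C2CCCC1CCC2 (boron stays only in 12); hydrogen peroxide, OO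
Why: Hydroboration–oxidation of the 1,1-disubstituted diene terminus places boron on the terminal carbon and delivers hydrogen to C9 from the α-face, opposite the axial angular methyl on the neighbouring C10, which sets the 9β-CH2OH/9α-H centre; the trisubstituted C7=C8 bond is much slower toward 9-BBN.

Step 9
Reactants: 13 triol
Product: 14 bis-TBS ether (C8-CH2OTBS and C9-CH2OTBS; free 1β-OH and 4β-OH)
Conditions: TBSCl (1.05 equiv), imidazole, CH2Cl2, −20 to 0 °C
Reagents that add atoms: tert-butyldimethylsilyl chloride, CC(C)(C)[Si](C)(C)Cl
Why: Silylation is selective for the primary alcohol over the hindered secondary C1 and tertiary C4 hydroxyls.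

Step 10
Reactants: 14 bis-TBS ether; 15 3-phenylprop-2-ynoic acid
Product: 16 1β-phenylpropiolate
Conditions: DCC, DMAP (cat.), CH2Cl2, 0 °C to rt
Reagents that add atoms: 15 3-phenylprop-2-ynoic acid, OC(=O)C#Cc1ccccc1
Why: Steglich esterification acylates the secondary C1 alcohol with retention, while the tertiary C4 alcohol is inert; the alkyne avoids any Z/E isomerisation during acylation.

Step 11
Reactants: 16 1β-phenylpropiolate
Product: 17 1β-(Z)-cinnamate
Conditions: H2 (1 atm), Pd/CaCO3 poisoned with Pb(OAc)2, quinoline, EtOAc, rt
Reagents that add atoms: none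
Why: Lindlar semihydrogenation adds hydrogen syn to the alkyne and should give the Z-alkene; the trisubstituted C7=C8 bond is not reduced by the poisoned catalyst.

Step 12
Reactants: 17 1β-(Z)-cinnamate
Product: 18 diol: 8,9β-bis(hydroxymethyl)-4-methylidene compound
Conditions: 48% aq. HF, MeCN, 0 °C to rt
Reagents that add atoms: none
Why: HF cleaves both primary TBS ethers and promotes the acid-mediated anti Peterson elimination of the tertiary β-hydroxysilane, which can only give the exocyclic C4 methylene; C3 and C5 are untouched.

Step 13
Reactants: 18 diol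
Product: 20 target dialdehyde (1R,3S,5S,9R,10S), via bis-alkoxysulfonium salt 19 (not isolated)
Conditions: (COCl)2, DMSO, CH2Cl2, −78 °C; then Et3N, −78 to −40 °C; cold pH 7 buffer
Reagents that add atoms: dimethyl sulfoxide, CS(C)=O (its SMe2 unit is carried only by 19; nothing is left in 20)
Why: Swern oxidation of an ene-1,4-diol to the dialdehyde at low temperature is the established way to avoid lactol/lactone formation and should leave the base-sensitive 9β-formyl centre unepimerised if quenched cold.

## Compound list

1 | 4-chlorobut-2-yn-1-ol | OCC#CCCl | starting material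
2 | tert-butyl[(4-chlorobut-2-yn-1-yl)oxy]dimethylsilane | CC(C)(C)[Si](C)(C)OCC#CCCl | intermediate
3 | vinylmagnesium bromide | C=C[Mg]Br | starting material
4 | tert-butyldimethyl[(2-vinylbuta-2,3-dien-1-yl)oxy]silane | C=C=C(CO[Si](C)(C)C(C)(C)C)C=C | intermediate
5 | 2,5-dimethyl-1,4-benzoquinone | CC1=CC(=O)C(C)=CC1=O | starting material
6 | cis-fused enedione (10β-Me, 5β-H) | O=C1C(C)=CC(=O)[C@]2(C)C(=C)C(CO[Si](C)(C)C(C)(C)C)=CC[C@H]12 | intermediate
7 | trans-fused enedione (10β-Me, 5α-H) | O=C1C(C)=CC(=O)[C@]2(C)C(=C)C(CO[Si](C)(C)C(C)(C)C)=CC[C@@H]12 | intermediate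
8 | trans-fused 1,4-diketone (3β-Me) | O=C1[C@@H](C)CC(=O)[C@]2(C)C(=C)C(CO[Si](C)(C)C(C)(C)C)=CC[C@@H]12 | intermediate
9 | (trimethylsilyl)methylmagnesium chloride | C[Si](C)(C)C[Mg]Cl | starting material
10 | 4β-hydroxy-4α-[(trimethylsilyl)methyl] C1-ketone | C[Si](C)(C)C[C@]1(O)[C@@H](C)CC(=O)[C@]2(C)C(=C)C(CO[Si](C)(C)C(C)(C)C)=CC[C@@H]12 | intermediate
11 | 1β,4β-diol | C[Si](C)(C)C[C@]1(O)[C@@H](C)C[C@@H](O)[C@]2(C)C(=C)C(CO[Si](C)(C)C(C)(C)C)=CC[C@@H]12 | intermediate
12 | B-alkyl-9-BBN adduct, C1 oxygen also borylated | C[Si](C)(C)C[C@]1(O)[C@@H](C)C[C@@H](OB3C4CCCC3CCC4)[C@]2(C)[C@@H](CB3C4CCCC3CCC4)C(CO[Si](C)(C)C(C)(C)C)=CC[C@@H]12 | intermediate (not isolated)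
13 | triol with 9β-hydroxymethyl | C[Si](C)(C)C[C@]1(O)[C@@H](C)C[C@@H](O)[C@]2(C)[C@@H](CO)C(CO[Si](C)(C)C(C)(C)C)=CC[C@@H]12 | intermediate
14 | bis-TBS ether | C[Si](C)(C)C[C@]1(O)[C@@H](C)C[C@@H](O)[C@]2(C)[C@@H](CO[Si](C)(C)C(C)(C)C)C(CO[Si](C)(C)C(C)(C)C)=CC[C@@H]12 | intermediate
15 | 3-phenylprop-2-ynoic acid | OC(=O)C#Cc1ccccc1 | starting material
16 | 1β-phenylpropiolate | C[Si](C)(C)C[C@]1(O)[C@@H](C)C[C@@H](OC(=O)C#Cc3ccccc3)[C@]2(C)[C@@H](CO[Si](C)(C)C(C)(C)C)C(CO[Si](C)(C)C(C)(C)C)=CC[C@@H]12 | intermediate
17 | 1β-(Z)-cinnamate | C[Si](C)(C)C[C@]1(O)[C@@H](C)C[C@@H](OC(=O)/C=C\c3ccccc3)[C@]2(C)[C@@H](CO[Si](C)(C)C(C)(C)C)C(CO[Si](C)(C)C(C)(C)C)=CC[C@@H]12 | intermediate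
18 | 8,9β-bis(hydroxymethyl)-4-methylidene diol | C=C1[C@@H](C)C[C@@H](OC(=O)/C=C\c3ccccc3)[C@]2(C)[C@@H](CO)C(CO)=CC[C@@H]12 | intermediate
19 | bis(alkoxydimethylsulfonium) dichloride | C=C1[C@@H](C)C[C@@H](OC(=O)/C=C\c3ccccc3)[C@]2(C)[C@@H](CO[S+](C)C)C(CO[S+](C)C)=CC[C@@H]12.[Cl-].[Cl-] | intermediate (not isolated)
20 | target dialdehyde CNP0146135.2 | C=C1[C@@H](C)C[C@@H](OC(=O)/C=C\c2ccccc2)[C@]2(C)[C@@H](C=O)C(C=O)=CC[C@@H]12 | target

## Step count and risks

Total steps: 13. Longest linear sequence: 13 steps (1 to 20).

Most likely to fail: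

Step 3. The cationic boron Lewis acid may oligomerise the vinylallene, or face and regioselectivity may be eroded on this untested diene class. The fallback sets out from 4 and 5 and uses known chemistry. The uncatalysed thermal cycloaddition (toluene, 60 °C) should give 6 as the racemate, that is together with the mirror-image adduct F1. Step 4 is run on the mixture, giving 7 together with the mirror-image trans-enedione F2. The pair is then separated by preparative chromatography on a chiral stationary phase (amylose tris(3,5-dimethylphenylcarbamate)), and the route is rejoined at 7.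

Step 8. Hydroboration may lose face selectivity at C9 or compete at C7=C8, because the boryl ether formed at the C1 oxygen crowds the approach to the terminal carbon. The fallback sets out from 11 and delivers the hydride intramolecularly. Silylation of the C1 hydroxyl with 1,1,3,3-tetramethyldisilazane should give the dimethylsilyl ether F4. Hydrosilylation with Pt2[(CH2=CHSiMe2)2O]3 (toluene, 60 °C) should then put silicon on the terminal carbon and hydrogen on C9, closing the six-membered cyclic siloxane F5. Tamao oxidation (H2O2, KF, KHCO3, THF/MeOH) rejoins the route at 13.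

Step 4. The cis/trans equilibrium may not lie far enough on the trans side, or the base may move the exocyclic diene into conjugation on prolonged exposure. The fallback sets out from 6 and replaces thermodynamic by kinetic control. Deprotonation at C5 with KN(SiMe3)2 (THF, −78 °C) should give the potassium enolate F3. A cold quench with acetic acid should protonate C5 from the face opposite the angular methyl, rejoining the route at 7.

Further compounds
F1 | step 3 | mirror-image cis-fused adduct (enantiomer of 6) | O=C1C(C)=CC(=O)[C@@]2(C)C(=C)C(CO[Si](C)(C)C(C)(C)C)=CC[C@@H]12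
F2 | step 3 | mirror-image trans-fused enedione (enantiomer of 7) | O=C1C(C)=CC(=O)[C@@]2(C)C(=C)C(CO[Si](C)(C)C(C)(C)C)=CC[C@H]12
F3 | step 4 | potassium C4-enolate of 6 | [K+].[O-]C1=C2CC=C(CO[Si](C)(C)C(C)(C)C)C(=C)[C@@]2(C)C(=O)C=C1C
F4 | step 8 | C1 O-dimethylsilyl ether of 11 | C[Si](C)(C)C[C@]1(O)[C@@H](C)C[C@@H](O[SiH](C)C)[C@]2(C)C(=C)C(CO[Si](C)(C)C(C)(C)C)=CC[C@@H]12
F5 | step 8 | cyclic siloxane bridging the C1 oxygen and the C9 methylene carbon | C[Si](C)(C)C[C@]1(O)[C@@H](C)C[C@@H](O[Si]3(C)C)[C@]2(C)[C@@H](C3)C(CO[Si](C)(C)C(C)(C)C)=CC[C@@H]12
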